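Tuesday's flask and Friday's flask took the same charge and were stopped at 50 h and 80 h.

the same everywhere: Q 0.056 M (fed, over 4.0 h); X 0.0560 M; J 1.12 mM
- Tuesday's: time 50 h
- Friday's: time 80 h

    Q + X ⇌ L + G (K1 = 15, k1 = 540 /M/h)
    X + J → X.J (k2 = 25 /M/h)
    G → Z (k3 = 0.067 /h)
    2 Q → Q2 (k4 = 0.0031 /M/h)

* which of the two ends with the longer chains by the average number of monomer units in a chain (unreacted monomers counted as chains of one) ("neither" if they lie within 10%) (Tuesday's / Friday's / neither)
* average number of monomer units in a chain (unreacted monomers counted as chains of one) at the end, Tuesday's
* average number of monomer units in a chain (unreacted monomers counted as chains of one) at the end, Friday's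

- percent here means Q units held: one Q2 counts as two
- for a step with 2 of a species take k times the square, and two of it per event
- each molecule carries two end groups: a chain counts once for every two ends that are left, dead ends included; the units are half of the end groups of the two monomers charged
- a link that another step uses up counts as cut, two dead ends; so do two ends of one kind that react with each other
- run time (Tuesday's): 50 h

I compared rates at one moment first. Against X at its charge, a J goes at 1.40 /h, faster than the 0.067 /h at which a G leaves, so I expected J to be tied up early as X.J in both flasks, which puts [Q] above [X] by the J charged. I dropped Q2, since even with [Q] at the charge a Q goes that way at 3.47 × 10⁻⁴ /h, far less than 0.067 /h. After the feed the chains then number [Q], and the length is the Q charged over [Q]. That gives a ceiling, the units charged over the J charged, 50.0, the length at which [X] reaches zero.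

Then came G. With [L] near the charge, a G returns through the back step at 2.02 /h, which is 30.1 times 0.067 /h and faster. As [L] rises, that comparison does not weaken. So after the feed I held the exchange at equilibrium, with the removal of G as the rate-limiting step. Taking [L] as the charge, a length then stands for a definite [G]: 15 times the charge over the length, times the difference between one over the length and one over the ceiling. The two flasks lie on one curve, and each stops at the [G] it has reached. Friday's has 2.90 more half-lives of G by that step alone, at 10 h each. I committed to Friday's being longer, without a length of my own.

The forecast gave Friday's, with 13.9 for Tuesday's and 22 for Friday's, and its ground was this: “The slow step is removal of G.”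

Friday's ended longer, at 21.8 units a chain against 13.8 in Tuesday's. Its [G] read 0.00102 M, against 0.00340 M in Tuesday's. With the ceiling, Friday's length gives [G] of 9.95 × 10⁻⁴ M beside that reading. Friday's flask read at 8.0 d had reached 43.1, still below the ceiling of 50.0, and that length gives [G] of 6.26 × 10⁻⁵ M, where the flask held 6.16 × 10⁻⁵ M.

Its constants were chosen freely; the flask was simulated.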